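This flask cannot make more product than its partner can supply. If one partner goes into each product, the balance of the partner, the limiting reagent, caps the reacted starting material at the ceiling C, the partner charge divided by the starting material charge: C = 95.0 %.

the same everywhere: starting material 0.50 M
- Wednesday's: partner 0.475 M; the very flask that is asked about, followed so far
- Saturday's: partner 0.95 M; run made earlier
- flask: partner 0.475 M; time 15 h

- Wednesday's (time / h: starting material / %, product / %): 0.200: 40, 63; 0.667: 21, 81; 1.00: 16, 84; 1.50: 10, 87; 2.50: 9, 91; 3.00: 9, 92
- Saturday's (time / h: starting material / %, product / %): 0.833: 7, 91; 1.33: 10, 93; 2.50: 3, 100; 4.00: 3, 97; 6.00: 0, 96; 10.0: 0, 100

(scatter of a reading: 1.5 percentage points)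

- the reaction counts as stopped when no species that holds the starting material changes by six tenths of a point or more over the second half of the time

- at 15 h, what has stopped the reaction, if anything has (the partner has run out first / it is still moving / all of the starting material has reacted / forward and back rates have come level)
- how much of the starting material has reacted by 15 h
- how much product there is at 15 h, in percent of the starting material charged

Is the levelling in Wednesday's run this ceiling or a back reaction? Saturday's run, with twice the partner, reads 0 % starting material at 10.0 h, but a small remainder there would lie within the scatter of 1.5 percentage points, so that run does not tell the two apart. I assume no back reaction, and on that assumption I expect C to stop Wednesday's flask.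

How far off is that flask? Averaging reacted starting material and product, I read a gap g below C of 6.5 points at 1.50 h and 3.5 points at 3.00 h, about half across that interval.

Does it close in time? If g keeps that ratio per interval, which is my assumption, it is 0.55 points at 7.50 h and 0.025 points at 15 h. The change over the second half therefore stays inside the stopping mark, and less than the scatter. I commit to a stop at C, and the reading to watch is starting material stalling at 5.00 % instead of falling to zero.

The forecast says it is still moving, with 93.5 % reacted and 93.5 % product, on the ground that “The rate therefore seems to fall as the reaction proceeds”, and my reckoning differs from it on the stop.

The flask gives the partner has run out first, with 95.0 % reacted and 95.0 % product.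

    starting material + partner → product, rate k1*[starting material]^2*[partner]^0.5 (k = 32.0 M⁻¹·⁵ h⁻¹)

At 15.0 h this flask has partner at 0 % of its charge, and its 95.0 % reacted stands against C = 95.0 %. In the neighbour charged with 0.12 M of partner, the same balance gives C = 24.0 %. That neighbour reaches 24.0 % reacted and 24.0 % product, with partner at 0 % and 76.0 % starting material left at 15.0 h.

(The earlier runs and the new flask were computed with constants of no real substance; the scatter is artificial.)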